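(All constants were chosen freely; the run is a simulation.)

Colleague, you asked for a quick number and your hunch is that feeding D slowly costs little; I think it costs more.

    J + Z → J.Z (k1 = 1.0 M⁻¹ s⁻¹)
    G + X → G.X (k2 = 4.0 M⁻¹ s⁻¹)
    G → Z (k3 = 0.0029 s⁻¹)
    D + Z → D.Z (k4 = 6.9 M⁻¹ s⁻¹)

common to all: J 5.00 mM; X 2.00 mM; time 30 min
- ash: G 10 mM; D 20.0 mM; everything together at the start
- elm: G 10 mM (in portions, 3, over 25 min); D 20.0 mM; first portion at the start, last at 25 min
- alder: G 10 mM (fed, over 25 min); D 20.0 mM; all else is in the flask from the start; the feed brings no volume worth counting
- maple: G 10 mM; D 20.0 mM (fed, over 25 min); all else is in the flask from the start; the feed brings no volume worth counting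

- which flask leads in amount of D.Z, in percent of the G charged ("all alike" within 1.5 percentage points) (ash / elm / alder / maple / all alike)
- how much D.Z is there at the end, in percent of the G charged: ash
- how much D.Z is there at the end, in percent of the G charged: elm
- how much D.Z is there at the end, in percent of the G charged: alder
- how much D.Z is there at the end, in percent of the G charged: maple

**Main term.** X lasts about 0.417 min against a mean life of G of 5.75 min, so in ash and maple I book 20.0% of the G as lost to X, which leaves 80.0% to pass through Z.

**Leak ratio.** The small term is what J takes of Z. Define the leak ratio as the rate of J + Z over the rate of D + Z with both at full charge, 0.0362, the inverse of a selectivity factor. At any moment, multiply it by the fraction of its charge that J has free in the flask over the same fraction for D.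

**Ash.** D's mean fraction in ash is about 0.800, so with J's fraction held at one the leak is about 0.0453 and D.Z comes to about 76.5%.

**Maple.** Within one mean life of G, the feed in maple has delivered a fraction 0.230 of D. Taking that fraction for the whole passage of G, with J's fraction held at one, the leak is about 0.158 and D.Z about 69.1%. Part of the delivered D is used, which lowers D's fraction, while G that turns over later meets more delivered D, so this is an estimate and no bound; I lean below it. I reckon no number for elm or alder.

**The forecast.** It names ash as leader, with ash 76.2%, elm 61.5%, alder 67.5% and maple 69%. On maple its ground is: “In maple, D is scarce early, so Z builds up”. We part there: its central value stands at my estimate before the used D is counted, and I lean below it.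

**The run.** The leader is ash, with ash 76.2%, elm 61.5%, alder 67.8% and maple 59.7%, so the forecast is 9.3 percentage points high on maple. Watch J.Z against D.Z: maple ends at 19.9% to 59.7%, a ratio of 0.333, while ash ends at 3.36% to 76.2%, a ratio of 0.0441. Read through 0.0362, these give D's fraction over J's, on average as Z met them, as 0.821 in ash and 0.109 in maple, the maple reading lying below the 0.230 I took for delivered D.

**Second flask.** With 12 mM of D and the rest as in ash, the leak ratio becomes 0.0604, D's mean fraction about 0.667, and D.Z about 73.4%. The run gives 73.2%, with J.Z at 6.37%.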